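## Analysis of the target

Agrimol C is an open, achiral chain of three fully substituted benzene rings and has no stereocenter. The central ring B is a phloroglucinol with a butanoyl group at C1, hydroxyls at C2, C4 and C6, and methylene bridges at C3 and C5. Each bridge leads to C1' of an identical ring A, which carries hydroxyls at C2' and C6', a methyl group at C3', a methoxy group at C4' and a butanoyl group at C5'; a mirror plane through C1 and C4 of ring B makes the two rings A equivalent, so they can be made once and attached in one operation. The sensitive parts are the seven free phenols (oxidised by air under base) and the two diarylmethane bridges, which can exchange under acid or strong base through quinone methides, so the late steps must be mild and close to neutral. The difficulties are threefold: telling apart the three oxygens of ring A (the single methyl ether sits in the most crowded place, between the methyl and the acyl group), assembling A–CH2–B–CH2–A without a statistical mixture, and introducing three acyl groups. The route rests on one feature: every butanoyl carbonyl is ortho to a free hydroxyl, the C1 carbonyl of ring B between the C2 and C6 hydroxyls and the C5' carbonyl of each ring A between the C4' methoxy and the C6' hydroxyl. Each ketone is thus formally the adduct of the formyl C–H bond of a salicylaldehyde to propene.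

## Retrosynthetic reasoning

**Agrimol C (20) to tris-aldehyde 14 and three molecules of propene (15).** The three bonds between each carbonyl carbon and C2 of its butanoyl chain are cut. They are cut there because the ortho hydroxyl can hold a metal next to the formyl C–H bond, so the aldehyde carbon can be used with reversed polarity and no acyl anion equivalent or protecting group is needed. The gain is that all three ketones appear in one atom-economical operation at the very end, on the unprotected skeleton. The forward reaction has to add each of the three formyl C–H bonds across one molecule of 15, with the carbon–carbon bond going to the terminal carbon, without decarbonylation and without touching the bridges.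

**Tris-aldehyde 14 to bis-aminomethyl compound 12 and two molecules of aldehyde 8.** The two bonds between the bridge carbons and C1' of the rings A are cut. The bridge carbons stay on ring B as aminomethyl groups that can leave to give ortho-quinone methides. Putting both electrophilic carbons on ring B, which then has no free position, and giving ring A its single free, doubly hydroxyl-flanked carbon as the nucleophile fixes the A–B–A order. A direct three-component condensation with 10 would give every combination of rings. The forward step has to alkylate carbon, not oxygen, and must not scramble the bridges.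

**Compound 12 to 2,4,6-trihydroxybenzaldehyde (9) and two molecules of formaldehyde (10).** The two bonds from C3 and C5 of ring B to the bridge carbons are cut in a twofold phenolic Mannich reaction with a secondary amine. Ring B has exactly two open positions, both between hydroxyls, so the count of aminomethyl groups is fixed by the substrate.

**Aldehyde 8 to its silyl ether 7 and then to 3.** The C6–O bond of the benzaldehyde (C6'–O of ring A in the target) is cut. This hydroxyl is the one that will later hold the metal, and its position ortho to the formyl group is exactly the position a masked formyl group can direct a lithium base to. In 3 the only ring hydrogen ortho to the formyl group is at C6, so the regiochemistry is set by the substrate; an electrophilic oxygenation could not reach this carbon, which is meta to both existing oxygens. The forward sequence has to metalate C6, not C5, trap with a borate ester and oxidise carbon–boron to carbon–oxygen without oxidising the aldehyde.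

**Compound 3 to 2 and to 2,4-dihydroxy-3-methylbenzaldehyde (1).** The two oxygens of 1 differ already: O4 is free and the more acidic, O2 is hydrogen-bonded to the formyl group. O4 is therefore capped first with a bulky triisopropylsilyl group and O2 is then methylated, which places the methyl ether between the formyl and the methyl group as the target requires. A silyl ether is chosen over a benzyl ether for two reasons: it has no benzylic hydrogens for the alkyllithium to attack, and it directs metalation poorly, so C5 is left alone. It is also removed by fluoride without hydrogen near an aldehyde.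

## Alternatives that were turned down

**Alternative 1:** Both rings A are built, not bought. Each is cut across C1'–C6' and C2'–C3', leading back to bis(silyloxyalkyne) A2 (ring B already carrying both bridge carbons) and two molecules of cyclobutenone A3.
- Forward key step: heating opens A3 to a vinylketene, which adds (2+2) to each silyloxyalkyne of A2. The 4π opening of the new four-membered ring and a 6π electrocyclisation then give both benzene rings of A1 (a twofold Danheiser benzannulation).
- For it: the pattern of ring A (hydroxyl at C6', silyloxy at C2', methyl at C3', methoxy at C4') is written into the two partners, and the bridges are ordinary carbon–carbon bonds from the start. On both points it is stronger than the chosen route, which needs a directed metalation and a selective bridging step.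
- Against it: A1 carries none of the three butanoyl groups. They would have to follow by threefold Friedel–Crafts or Fries chemistry in the presence of three benzyl ethers, two silyl ethers and two acid-labile diarylmethane links, and five protecting groups then have to come off. A2 needs two-directional ynolate chemistry on a crowded benzene, and silyl ynol ethers are fragile.
- Comparison: the sequence would be well over twice as long. The chosen route offers instead a protecting-group-free end game in which the three acyl groups come from 15 in one step.

**Alternative 2:** Ring B is built last. C3–C4 and C4–C5 are cut, which leads back to the open-chain diketone A5 and dimethyl carbonate A6 as the one-carbon unit.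
- Forward key step: the polyanion of A5 attacks A6 through one terminal α-carbon, and the second terminal α-carbon then closes the ring on the new ester, giving the triol A4.
- For it: the bridges are part of a carbon chain, so no bridge scrambling is possible. Ring A carries two identical benzyl ethers, so its oxygens need not be told apart. On both points it is stronger than the chosen route.
- Against it: the second ring-closing acylation must go through carbon, while closure through the enolate oxygen (lactonisation) is the usual course for such dioxo esters, and the trianion has to be regenerated after the first acylation. A4 again lacks all three butanoyl groups, so three late acylations on a polyphenol with acid-labile bridges and four debenzylations remain.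
- Comparison: the chosen route places the acyl carbons as formyl groups on the monomers, where this is easy, and converts them at the end without acid.

**Alternative 3:** Ring A is disconnected at C6'–O and C5'–C(=O) together, to a 5',6'-aryne (from silyl triflate A8) and butanoic acid A9.
- Forward key step: fluoride releases the aryne; the carboxylate adds through oxygen at C6', the carbon remote from the methoxy group, and the aryl anion at C5' takes over the acyl group to give ketone A7.
- For it: carbon–oxygen and carbon–carbon bonds form in one step, the methoxy group next to the aryne fixes the regiochemistry, and the reaction type is established for single rings. On precedent it is stronger than the chosen key step.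
- Against it: it makes only the ring A monomer; the ring B ketone, the debenzylation and both bridges remain. A8 is a pentasubstituted silyl triflate that needs several steps, one of which installs a phenol oxygen only to discard it as triflate before oxygen is brought back from A9. Simple O-arylation without acyl transfer competes.
- Comparison: per ring it is no shorter than the path to 8. The chosen route gets all three ketones from simple aldehydes in one catalytic step on the assembled skeleton, with 15 as the only added reagent.

Key step: step 7

Assumption: the target is the achiral constitution shown by its SMILES (no stereocenters); 1, 9, 10 (as formalin) and 15 are purchased.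

## Route

**Step 1**
Reactants: 1 2,4-dihydroxy-3-methylbenzaldehyde
Product: 2 2-hydroxy-3-methyl-4-[(triisopropylsilyl)oxy]benzaldehyde
Conditions: TIPSCl (1.05 equiv), imidazole, CH2Cl2, 0 °C to rt
Reagents that add atoms: chlorotri(propan-2-yl)silane (TIPSCl), CC(C)[Si](Cl)(C(C)C)C(C)C
Why: Silylation of a phenol; the 4-hydroxyl is free and the more acidic, while the 2-hydroxyl is hydrogen-bonded to the formyl group and flanked on both sides, so one equivalent of the bulky chloride should react at O4 only.

**Step 2**
Reactants: 2 2-hydroxy-3-methyl-4-[(triisopropylsilyl)oxy]benzaldehyde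
Product: 3 2-methoxy-3-methyl-4-[(triisopropylsilyl)oxy]benzaldehyde
Conditions: MeI, K2CO3, dry acetone, 45 °C
Reagents that add atoms: iodomethane, CI
Why: Williamson ether synthesis on the remaining chelated phenoxide; the hindered triisopropylsilyl ether should survive carbonate in a dry aprotic solvent.

**Step 3**
Reactants: 3 2-methoxy-3-methyl-4-[(triisopropylsilyl)oxy]benzaldehyde
Product: 7 6-hydroxy-2-methoxy-3-methyl-4-[(triisopropylsilyl)oxy]benzaldehyde, via lithium α-amino alkoxide 4 (not isolated), via C6-lithiated amino alkoxide 5 (not isolated), via aryl trimethoxyborate 6 (not isolated)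
Conditions: LiN(Me)CH2CH2NMe2 (from the diamine and n-BuLi), THF, −20 °C; n-BuLi (3 equiv), −20 °C; B(OMe)3, −78 °C to 0 °C; AcOH, 30% H2O2, 0 °C to rt; aq. NH4Cl
Reagents that add atoms: hydrogen peroxide, OO (the hydroxyl oxygen of 7); lithium [2-(dimethylamino)ethyl](methyl)amide, [Li+].C[N-]CCN(C)C (atoms in 4 to 6 only); n-butyllithium, [Li]CCCC (lithium in 5 and 6 only); trimethyl borate, COB(OC)OC (atoms in 6 only)
Why: Directed ortho-metalation of an aldehyde masked in the flask as its α-amino alkoxide, then borylation and oxidation; the chelating diamine arm delivers the alkyllithium to C6, the only ring C–H ortho to the masked formyl group, while the bulky, poorly coordinating silyl ether does not direct to C5. Peroxide under acetic acid converts C–B into C–OH without Dakin cleavage, and aqueous work-up releases the aldehyde from the hemiaminal (its transient stereocenter is lost).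

**Step 4**
Reactants: 7 6-hydroxy-2-methoxy-3-methyl-4-[(triisopropylsilyl)oxy]benzaldehyde
Product: 8 4,6-dihydroxy-2-methoxy-3-methylbenzaldehyde
Conditions: Bu4NF, AcOH, THF, 0 °C
Reagents that add atoms: none
Why: Fluoride cleavage of an aryl silyl ether; acetic acid buffers the phenoxide so that the electron-rich dihydroxybenzaldehyde is not left in base under air.

**Step 5**
Reactants: 9 2,4,6-trihydroxybenzaldehyde; 10 formaldehyde (2.2 equiv)
Product: 12 3,5-bis[(dimethylamino)methyl]-2,4,6-trihydroxybenzaldehyde, via mono-Mannich base 11 (not isolated)
Conditions: 37% aq. CH2O (2.2 equiv) premixed with 40% aq. Me2NH (2.2 equiv), EtOH, 0 °C to rt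
Reagents that add atoms: dimethylamine, CNC (2.2 equiv; one molecule ends up in each aminomethyl group)
Why: Twofold phenolic Mannich reaction; both open ring positions lie between two hydroxyls and each takes up one iminium ion formed from 10 and the amine, and no third position is available.

**Step 6**
Reactants: 12 3,5-bis[(dimethylamino)methyl]-2,4,6-trihydroxybenzaldehyde; 8 4,6-dihydroxy-2-methoxy-3-methylbenzaldehyde (2.2 equiv)
Product: 14 3,5-bis[(3-formyl-2,6-dihydroxy-4-methoxy-5-methylphenyl)methyl]-2,4,6-trihydroxybenzaldehyde, via mono-bridged Mannich base 13 (not isolated)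
Conditions: 1,4-dioxane, 100 °C, slow N2 stream
Reagents that add atoms: none
Why: Alkylation through ortho-quinone methides, the usual way to methylene-bridged acylphloroglucinols; on heating each aminomethylphenol loses dimethylamine (swept out) and the quinone methide is captured at C5 of 8, its only unsubstituted carbon, flanked by two hydroxyls. C-alkylation restores both aromatic rings and is the thermodynamic outcome.

**Step 7**
Reactants: 14 3,5-bis[(3-formyl-2,6-dihydroxy-4-methoxy-5-methylphenyl)methyl]-2,4,6-trihydroxybenzaldehyde; 15 propene (3 equiv)
Product: 20 agrimol C (1-{3,5-bis[(3-butanoyl-2,6-dihydroxy-4-methoxy-5-methylphenyl)methyl]-2,4,6-trihydroxyphenyl}butan-1-one), via ring A monoketone 16 (not isolated), via ring B monoketone 17 (not isolated), via ring A/ring A diketone 18 (not isolated), via ring A/ring B diketone 19 (not isolated)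
Conditions: [Rh(cod)Cl]2 (10 mol%), 1,1'-bis(diphenylphosphino)ferrocene (20 mol%), K3PO4 (30 mol%), propene (6 bar, in excess of the 3 equiv consumed), 1,4-dioxane, 80 °C, sealed vessel
Reagents that add atoms: propene, CC=C (this is compound 15; three molecules are built into 20, one at each formyl carbon, and nothing else adds atoms)
Why: Proposed new method: a threefold intermolecular chelation-assisted hydroacylation on a heptaphenolic tris-aldehyde, in which each of the three formyl groups of 14 takes up one molecule of 15 (C27H26O12 + 3 C3H6 = C36H44O12); the closest known reaction type is the rhodium-catalysed, linear-selective hydroacylation of terminal alkenes with salicylaldehydes. A phenoxide oxygen ortho to a formyl group binds monovalent rhodium, the formyl C–H adds oxidatively to give a five-membered acyl rhodium hydride chelate of trivalent rhodium, 15 inserts into Rh–H, and reductive elimination joins the acyl carbon to the terminal CH2 and returns monovalent rhodium. The chelate holds the acyl group in place and so should hold back decarbonylation, the usual failure of intermolecular hydroacylation. No ring closes and no stereocenter is formed. The selectivity needed is linear over branched insertion (butanoyl, not 2-methylpropanoyl); it should come from crowding at the metal, since each acyl carbon sits between two ortho oxygen substituents and rhodium carries a wide bisphosphine, which favours the primary propyl group. Chemoselectivity rests on each of the three formyl groups having an ortho hydroxyl (C2/C6 on ring B, C6' on each ring A), so only these three C–H bonds can enter the chelate; proton exchange among the seven hydroxyls is fast, so a catalytic amount of base should serve all sites. The partly acylated species 16 to 19, formed in no fixed order, keep the same salicylaldehyde units and should react on with further 15 under the same conditions until all three sites are converted.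

## Compound list

1 | 2,4-dihydroxy-3-methylbenzaldehyde | Cc1c(O)ccc(C=O)c1O | starting material
2 | 2-hydroxy-3-methyl-4-[(triisopropylsilyl)oxy]benzaldehyde | CC(C)[Si](Oc1ccc(C=O)c(O)c1C)(C(C)C)C(C)C | intermediate
3 | 2-methoxy-3-methyl-4-[(triisopropylsilyl)oxy]benzaldehyde | COc1c(C=O)ccc(O[Si](C(C)C)(C(C)C)C(C)C)c1C | intermediate
4 | lithium α-amino alkoxide of 3 with N,N,N'-trimethylethane-1,2-diamine (racemic hemiaminal carbon) | CN(C)CCN(C)C([O-])c1ccc(O[Si](C(C)C)(C(C)C)C(C)C)c(C)c1OC.[Li+] | intermediate (not isolated)
5 | C6-lithiated α-amino alkoxide | CN(C)CCN(C)C([O-])c1c([Li])cc(O[Si](C(C)C)(C(C)C)C(C)C)c(C)c1OC.[Li+] | intermediate (not isolated)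
6 | dilithium aryl trimethoxyborate of the α-amino alkoxide | CN(C)CCN(C)C([O-])c1c([B-](OC)(OC)OC)cc(O[Si](C(C)C)(C(C)C)C(C)C)c(C)c1OC.[Li+].[Li+] | intermediate (not isolated)
7 | 6-hydroxy-2-methoxy-3-methyl-4-[(triisopropylsilyl)oxy]benzaldehyde | COc1c(C=O)c(O)cc(O[Si](C(C)C)(C(C)C)C(C)C)c1C | intermediate
8 | 4,6-dihydroxy-2-methoxy-3-methylbenzaldehyde | COc1c(C=O)c(O)cc(O)c1C | intermediate
9 | 2,4,6-trihydroxybenzaldehyde | O=Cc1c(O)cc(O)cc1O | starting material
10 | formaldehyde | C=O | starting material
11 | 3-[(dimethylamino)methyl]-2,4,6-trihydroxybenzaldehyde | O=Cc1c(O)cc(O)c(CN(C)C)c1O | intermediate (not isolated)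
12 | 3,5-bis[(dimethylamino)methyl]-2,4,6-trihydroxybenzaldehyde | O=Cc1c(O)c(CN(C)C)c(O)c(CN(C)C)c1O | intermediate
13 | 3-[(dimethylamino)methyl]-5-[(3-formyl-2,6-dihydroxy-4-methoxy-5-methylphenyl)methyl]-2,4,6-trihydroxybenzaldehyde | O=Cc1c(O)c(CN(C)C)c(O)c(Cc2c(O)c(C)c(OC)c(C=O)c2O)c1O | intermediate (not isolated)
14 | 3,5-bis[(3-formyl-2,6-dihydroxy-4-methoxy-5-methylphenyl)methyl]-2,4,6-trihydroxybenzaldehyde | O=Cc1c(O)c(Cc2c(O)c(C)c(OC)c(C=O)c2O)c(O)c(Cc2c(O)c(C)c(OC)c(C=O)c2O)c1O | intermediate
15 | propene | CC=C | starting material
16 | 3-[(3-butanoyl-2,6-dihydroxy-4-methoxy-5-methylphenyl)methyl]-5-[(3-formyl-2,6-dihydroxy-4-methoxy-5-methylphenyl)methyl]-2,4,6-trihydroxybenzaldehyde | O=Cc1c(O)c(Cc2c(O)c(C)c(OC)c(C=O)c2O)c(O)c(Cc2c(O)c(C)c(OC)c(C(=O)CCC)c2O)c1O | intermediate (not isolated)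
17 | 3,3'-[(5-butanoyl-2,4,6-trihydroxy-1,3-phenylene)bis(methylene)]bis(2,4-dihydroxy-6-methoxy-5-methylbenzaldehyde) | CCCC(=O)c1c(O)c(Cc2c(O)c(C)c(OC)c(C=O)c2O)c(O)c(Cc2c(O)c(C)c(OC)c(C=O)c2O)c1O | intermediate (not isolated)
18 | 3,5-bis[(3-butanoyl-2,6-dihydroxy-4-methoxy-5-methylphenyl)methyl]-2,4,6-trihydroxybenzaldehyde | O=Cc1c(O)c(Cc2c(O)c(C)c(OC)c(C(=O)CCC)c2O)c(O)c(Cc2c(O)c(C)c(OC)c(C(=O)CCC)c2O)c1O | intermediate (not isolated)
19 | 3-({3-butanoyl-5-[(3-butanoyl-2,6-dihydroxy-4-methoxy-5-methylphenyl)methyl]-2,4,6-trihydroxyphenyl}methyl)-2,4-dihydroxy-6-methoxy-5-methylbenzaldehyde | CCCC(=O)c1c(O)c(Cc2c(O)c(C)c(OC)c(C=O)c2O)c(O)c(Cc2c(O)c(C)c(OC)c(C(=O)CCC)c2O)c1O | intermediate (not isolated)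
20 | agrimol C, 1-{3,5-bis[(3-butanoyl-2,6-dihydroxy-4-methoxy-5-methylphenyl)methyl]-2,4,6-trihydroxyphenyl}butan-1-one | CCCC(=O)c1c(O)c(Cc2c(O)c(C)c(OC)c(C(=O)CCC)c2O)c(O)c(Cc2c(O)c(C)c(OC)c(C(=O)CCC)c2O)c1O | target

## Step count and least certain steps

Total: 7 steps. Longest linear sequence: 6 steps (steps 1, 2, 3, 4, 6, 7); step 5 is a one-step side branch.

**Step 7 (key step, proposed new method).** The most likely failure is incomplete conversion, which would leave mixtures of partly acylated material that are hard to separate. The ortho-hydroxy ketone products and the many phenoxides can also bind rhodium and slow the catalyst. Decarbonylation of an acyl rhodium hydride would delete a formyl group, and branched insertion of 15 would give 2-methylpropanoyl groups. The fallback uses known chemistry only; it sets out from 7 and makes the ketones on the monomers. An excess of n-PrMgBr in THF (the first equivalent forms the magnesium phenoxide) adds to the aldehyde of 7 and should give racemic 2-(1-hydroxybutyl)-3-methoxy-4-methyl-5-[(triisopropylsilyl)oxy]phenol F1. MnO2 in CH2Cl2 oxidises the benzylic alcohol to 1-{6-hydroxy-2-methoxy-3-methyl-4-[(triisopropylsilyl)oxy]phenyl}butan-1-one F2, and Bu4NF/AcOH frees 1-(4,6-dihydroxy-2-methoxy-3-methylphenyl)butan-1-one F3. In parallel, purchased 1-(2,4,6-trihydroxyphenyl)butan-1-one F4 is taken through the Mannich reaction of step 5 to 1-{3,5-bis[(dimethylamino)methyl]-2,4,6-trihydroxyphenyl}butan-1-one F5. F5 is then heated with two equivalents of F3 as in step 6, which comes back to the route at 20.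

**Step 3.** Metalation may be incomplete or may occur at the wrong place (C5 next to the silyloxy group, or the ring methyl). The alkyllithium may attack silicon, and Dakin cleavage of the aldehyde may occur if the peroxide step turns basic. The fallback sets out from 9 and introduces the C-methyl group, so no ring hydroxylation is needed. MOMCl (2.2 equiv) and iPr2NEt protect the two more reactive hydroxyls to give 2-hydroxy-4,6-bis(methoxymethoxy)benzaldehyde F6. N-iodosuccinimide should iodinate ortho to the remaining chelated hydroxyl to give 2-hydroxy-3-iodo-4,6-bis(methoxymethoxy)benzaldehyde F7. Suzuki coupling with trimethylboroxine (Pd(dppf)Cl2, K2CO3, dioxane/water) gives 2-hydroxy-4,6-bis(methoxymethoxy)-3-methylbenzaldehyde F8, and MeI/K2CO3 gives 2-methoxy-4,6-bis(methoxymethoxy)-3-methylbenzaldehyde F9. HCl in MeOH removes both acetals and returns to the route at 8.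

**Step 6.** Bridge carbons may exchange by retro-Mannich reaction or ipso-substitution, giving symmetrical diarylmethanes and oligomers. The second alkylation may stop short, and the released amine may condense reversibly with formyl groups. In the fallback the roles of the rings are reversed. It sets out from 8, which with 10 and dimethylamine gives the Mannich base 3-[(dimethylamino)methyl]-2,4-dihydroxy-6-methoxy-5-methylbenzaldehyde F10. Two equivalents of F10 are heated with 9, whose two free positions act as the nucleophile, and the route is rejoined at 14.

**Step 2.** The silyl group may be lost under carbonate (the ether is para to a formyl group), followed by methylation at O4. The fallback sets out from 1 and carries O4 as a benzyl ether through the methylation only. BnBr/K2CO3 in MeCN gives 4-(benzyloxy)-2-hydroxy-3-methylbenzaldehyde F11, and MeI/K2CO3 in DMF gives 4-(benzyloxy)-2-methoxy-3-methylbenzaldehyde F12. Brief hydrogenolysis (H2, Pd/C, EtOAc) gives 4-hydroxy-2-methoxy-3-methylbenzaldehyde F13, and TIPSCl/imidazole returns to the route at 3.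

## Further compounds

F1 | step 7 | 2-(1-hydroxybutyl)-3-methoxy-4-methyl-5-[(triisopropylsilyl)oxy]phenol (racemic) | CCCC(O)c1c(O)cc(O[Si](C(C)C)(C(C)C)C(C)C)c(C)c1OC
F2 | step 7 | 1-{6-hydroxy-2-methoxy-3-methyl-4-[(triisopropylsilyl)oxy]phenyl}butan-1-one | CCCC(=O)c1c(O)cc(O[Si](C(C)C)(C(C)C)C(C)C)c(C)c1OC
F3 | step 7 | 1-(4,6-dihydroxy-2-methoxy-3-methylphenyl)butan-1-one | CCCC(=O)c1c(O)cc(O)c(C)c1OC
F4 | step 7 | 1-(2,4,6-trihydroxyphenyl)butan-1-one (purchased) | CCCC(=O)c1c(O)cc(O)cc1O
F5 | step 7 | 1-{3,5-bis[(dimethylamino)methyl]-2,4,6-trihydroxyphenyl}butan-1-one | CCCC(=O)c1c(O)c(CN(C)C)c(O)c(CN(C)C)c1O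
F6 | step 3 | 2-hydroxy-4,6-bis(methoxymethoxy)benzaldehyde | COCOc1cc(O)c(C=O)c(OCOC)c1
F7 | step 3 | 2-hydroxy-3-iodo-4,6-bis(methoxymethoxy)benzaldehyde | COCOc1cc(OCOC)c(C=O)c(O)c1I
F8 | step 3 | 2-hydroxy-4,6-bis(methoxymethoxy)-3-methylbenzaldehyde | COCOc1cc(OCOC)c(C=O)c(O)c1C
F9 | step 3 | 2-methoxy-4,6-bis(methoxymethoxy)-3-methylbenzaldehyde | COCOc1cc(OCOC)c(C=O)c(OC)c1C
F10 | step 6 | 3-[(dimethylamino)methyl]-2,4-dihydroxy-6-methoxy-5-methylbenzaldehyde | O=Cc1c(O)c(CN(C)C)c(O)c(C)c1OC
F11 | step 2 | 4-(benzyloxy)-2-hydroxy-3-methylbenzaldehyde | O=Cc1ccc(OCc2ccccc2)c(C)c1O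
F12 | step 2 | 4-(benzyloxy)-2-methoxy-3-methylbenzaldehyde | COc1c(C=O)ccc(OCc2ccccc2)c1C
F13 | step 2 | 4-hydroxy-2-methoxy-3-methylbenzaldehyde | COc1c(C=O)ccc(O)c1C
A1 | alternative 1 | 2,2'-{[2,4,6-tris(benzyloxy)-1,3-phenylene]bis(methylene)}bis[5-methoxy-4-methyl-3-(triisopropylsilyloxy)phenol] | COc1cc(O)c(Cc2c(OCc3ccccc3)cc(OCc3ccccc3)c(Cc3c(O)cc(OC)c(C)c3O[Si](C(C)C)(C(C)C)C(C)C)c2OCc2ccccc2)c(O[Si](C(C)C)(C(C)C)C(C)C)c1C
A2 | alternative 1 | 1,3,5-tris(benzyloxy)-2,4-bis[3-(triisopropylsilyloxy)prop-2-yn-1-yl]benzene | CC(C)[Si](OC#CCc1c(OCc2ccccc2)cc(OCc2ccccc2)c(CC#CO[Si](C(C)C)(C(C)C)C(C)C)c1OCc1ccccc1)(C(C)C)C(C)C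
A3 | alternative 1 | 3-methoxy-2-methylcyclobut-2-en-1-one | COC1=C(C)C(=O)C1
A4 | alternative 2 | 2,4-bis{[2,6-bis(benzyloxy)-4-methoxy-3-methylphenyl]methyl}benzene-1,3,5-triol | Oc1cc(O)c(Cc2c(OCc3ccccc3)cc(OC)c(C)c2OCc2ccccc2)c(O)c1Cc1c(OCc2ccccc2)cc(OC)c(C)c1OCc1ccccc1
A5 | alternative 2 | 1,7-bis[2,6-bis(benzyloxy)-4-methoxy-3-methylphenyl]heptane-3,5-dione | O=C(CCc1c(OCc2ccccc2)cc(OC)c(C)c1OCc1ccccc1)CC(=O)CCc1c(OCc2ccccc2)cc(OC)c(C)c1OCc1ccccc1
A6 | alternative 2 | dimethyl carbonate | COC(=O)OC
A7 | alternative 3 | 1-[4-(benzyloxy)-6-hydroxy-2-methoxy-3-methylphenyl]butan-1-one | CCCC(=O)c1c(O)cc(OCc2ccccc2)c(C)c1OC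
A8 | alternative 3 | 5-(benzyloxy)-3-methoxy-4-methyl-2-(trimethylsilyl)phenyl trifluoromethanesulfonate | COc1c(C)c(OCc2ccccc2)cc(OS(=O)(=O)C(F)(F)F)c1[Si](C)(C)C
A9 | alternative 3 | butanoic acid | CCCC(=O)O
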